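The target is read as the all-(4α→8) tetramer of (+)-catechin. Three units come from (+)-catechin itself; ring C of the third unit (the one bound through C4 to the terminal unit) is built de novo by a [3+3] anionic annulation. An α-thio benzylic carbanion on a 2-fluoro-4,6-dibenzyloxyphenyl ring (future C4, C4a, C8a) opens an enantiopure aryloxirane at its CH2 carbon (C3–C4) and the released C2 alkoxide displaces the fluoride (O1–C8a), so the pyran ring closes in one operation. The step exploits the benzylic C4 and the C8a position of ring A, whose two meta oxygens activate fluoride displacement. Sulfoxide elimination, face-selective epoxidation and flavan-4-yl cation couplings complete the tetramer.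

Key step: step 5

Remark: the SMILES is read as catechin-(4α→8)-catechin-(4α→8)-catechin-(4α→8)-catechin (every unit 2R and 2,3-trans, every interflavan bond 3,4-trans); flavan numbering (O1, C2, C3, C4, C4a, C5–C8, C8a) is used throughout, and compounds 1, 6 and 14 are taken as catalogue compounds.

Step 1
Reactants: 1 1,3,5-trifluorobenzene
Product: 2 1,3-bis(benzyloxy)-5-fluorobenzene
Conditions: BnOH (2.1 equiv), NaH (2.2 equiv), NMP, 0 °C → 90 °C
Reagents that add atoms: benzyl alcohol OCc1ccccc1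
Why: Twofold nucleophilic aromatic substitution (SNAr) by sodium benzyloxide should stop after the second exchange because each alkoxy group deactivates the ring towards the next one; no stereocenter is formed.

Step 2
Reactants: 2 1,3-bis(benzyloxy)-5-fluorobenzene
Product: 5 1,5-bis(benzyloxy)-3-fluoro-2-[(phenylsulfanyl)methyl]benzene, via aryllithium 3 (not isolated), via arylmagnesium bromide 4 (not isolated)
Conditions: n-BuLi, THF, −78 °C; MgBr2·OEt2, −78 °C; PhSCH2Cl, −78 °C → 0 °C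
Reagents that add atoms: chloromethyl phenyl sulfide ClCSc1ccccc1
Why: Directed ortho-lithiation should occur at the C–H flanked by fluorine and a benzyloxy group (the most acidic ring position), and after transmetalation the aryl Grignard reagent is alkylated by the α-chloro sulfide in an SN2 reaction; no stereocenter is formed.

Step 3
Reactants: 6 2-bromo-1-[3,4-bis(benzyloxy)phenyl]ethan-1-one
Product: 7 (1R)-2-bromo-1-[3,4-bis(benzyloxy)phenyl]ethan-1-ol
Conditions: (R)-2-methyl-CBS-oxazaborolidine (10 mol%), BH3·SMe2, THF, 0 °C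
Reagents that add atoms: none
Why: Corey–Bakshi–Shibata reduction, in which the (R)-oxazaborolidine–borane complex delivers hydride to the ketone face that places the aryl group in the large-group position, should set the carbinol center as R (the future C2 of the third unit).

Step 4
Reactants: 7 (1R)-2-bromo-1-[3,4-bis(benzyloxy)phenyl]ethan-1-ol
Product: 8 (2R)-2-[3,4-bis(benzyloxy)phenyl]oxirane
Conditions: K2CO3, MeOH/THF, 0 °C → rt
Reagents that add atoms: none
Why: Intramolecular Williamson etherification of the bromohydrin closes the oxirane at the CH2 carbon, so the C–O bond of the stereocenter is untouched and the R configuration is retained.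

Step 5
Reactants: 5 1,5-bis(benzyloxy)-3-fluoro-2-[(phenylsulfanyl)methyl]benzene; 8 (2R)-2-[3,4-bis(benzyloxy)phenyl]oxirane
Product: 11 (2S,4RS)-5,7-bis(benzyloxy)-2-[3,4-bis(benzyloxy)phenyl]-4-(phenylsulfanyl)chromane, via lithiated sulfide 9 (not isolated), via lithium alkoxide 10 (not isolated)
Conditions: 5, LiN(i-Pr)2, THF, −78 °C; 8, −78 °C → 0 °C; then KOt-Bu, 18-crown-6, DMPU, 80 °C
Reagents that add atoms: none
Why: The amide base removes the most acidic proton of 5 (benzylic and α to sulfur), the carbanion 9 (future C4) opens oxirane 8 at its CH2 carbon (future C3) by SN2 to form the C3–C4 bond, and the oxirane oxygen released as the C2 alkoxide 10 attacks, after Li/K exchange, the fluorine-bearing carbon (future C8a) in an intramolecular SNAr to form the O1–C8a bond. The closest known reaction types are the opening of terminal epoxides by α-thio organolithiums and the pyran closure of flavans by alkoxide SNAr on 3,5-dialkoxyfluorobenzenes. Ring C is the only ring closed, by an anionic addition–elimination at an aromatic carbon that gives the six-membered benzo-fused pyran. The only new stereocenter is C4 (bearing SPh), which is not controlled and is removed in step 6, while C2 is carried over from 8 unchanged because no bond at C2 is broken. The step needs attack at the CH2 carbon and not at the benzylic carbon of the electron-rich oxirane, which the hindered soft carbanion and the absence of any Lewis acid should secure, and it needs closure through O1 only, which is guaranteed because 10 holds a single alkoxide.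

Step 6
Reactants: 11 (2S,4RS)-5,7-bis(benzyloxy)-2-[3,4-bis(benzyloxy)phenyl]-4-(phenylsulfanyl)chromane
Product: 13 (2S)-5,7-bis(benzyloxy)-2-[3,4-bis(benzyloxy)phenyl]-2H-chromene, via sulfoxide 12 (not isolated)
Conditions: mCPBA (1.0 equiv), NaHCO3, CH2Cl2, −78 °C; then toluene, 80 °C
Reagents that add atoms: none
Why: Chemoselective sulfide oxidation followed by thermal syn-elimination of the benzylic sulfoxide (sulfoxide pyrolysis) should give the C3=C4 alkene only, because C3 carries the only β-hydrogens; the C4 stereocenter disappears and C2 is not touched.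

Step 7
Reactants: 14 (+)-catechin
Product: 15 5,7,3',4'-tetra-O-benzyl-(+)-catechin
Conditions: BnBr (4.4 equiv), K2CO3, DMF, 0 °C → rt
Reagents that add atoms: benzyl bromide BrCc1ccccc1
Why: Williamson etherification with a carbonate base deprotonates only the four phenols, so the secondary 3-OH should stay free and both stereocenters are untouched.

Step 8
Reactants: 13 (2S)-5,7-bis(benzyloxy)-2-[3,4-bis(benzyloxy)phenyl]-2H-chromene; 15 5,7,3',4'-tetra-O-benzyl-(+)-catechin
Product: 17 octa-O-benzyl catechin-(4α→8)-catechin (5,7,3',4'-benzyl ethers on both units; both 3-OH free), via 3β,4β-epoxyflavan 16 (not isolated)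
Conditions: dimethyldioxirane (DMDO), acetone/CH2Cl2, −40 °C; volatiles removed cold; then 15 (3 equiv), ZnCl2, THF/CH2Cl2, −78 °C → −20 °C
Reagents that add atoms: dimethyldioxirane CC1(C)OO1
Why: Dioxirane epoxidation of the electron-rich C3=C4 bond should occur on the face opposite to the C2 aryl group (this sets C3 with its oxygen β), and the labile benzylic epoxide is then opened at C4 with inversion by C8 of 15 in a ZnCl2-promoted Friedel–Crafts alkylation, the anti opening known from glycal epoxides, which sets C4 (aryl α, 3,4-trans) and leaves the 3-OH free.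

Step 9
Reactants: 15 5,7,3',4'-tetra-O-benzyl-(+)-catechin
Product: 18 (2R,3S,4S)-5,7,3',4'-tetra-O-benzyl-4-(2-ethoxyethoxy)catechin (4β ether)
Conditions: DDQ (2 equiv), 2-ethoxyethanol, CH2Cl2, rt
Reagents that add atoms: 2-ethoxyethanol CCOCCO
Why: DDQ-mediated benzylic oxidation abstracts hydride from C4 and the resulting quinone-methide-type cation is trapped by the alcohol on the face opposite to the C2 aryl group, which should give the 4β ether.

Step 10
Reactants: 18 (2R,3S,4S)-5,7,3',4'-tetra-O-benzyl-4-(2-ethoxyethoxy)catechin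
Product: 19 (2R,3S,4S)-3-O-acetyl-5,7,3',4'-tetra-O-benzyl-4-(2-ethoxyethoxy)catechin
Conditions: Ac2O, pyridine, DMAP (cat.), rt
Reagents that add atoms: acetic anhydride CC(=O)OC(C)=O
Why: DMAP-catalysed acylation of the secondary alcohol installs the participating 3-O-acetyl group without touching any stereocenter.

Step 11
Reactants: 17 octa-O-benzyl catechin-(4α→8)-catechin; 19 (2R,3S,4S)-3-O-acetyl-5,7,3',4'-tetra-O-benzyl-4-(2-ethoxyethoxy)catechin
Product: 20 dodeca-O-benzyl 3-O-acetylcatechin-(4α→8)-catechin-(4α→8)-catechin (acetate on the top unit)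
Conditions: TMSOTf (0.2 equiv), CH2Cl2, −78 °C → −40 °C, slow addition of 19 (1.0 equiv)
Reagents that add atoms: none
Why: Lewis acid mediated flavan-4-yl cation coupling (Friedel–Crafts alkylation): the cation from 19 is shielded on its β face by the neighbouring 3-O-acetyl group, so C8 of the upper unit of 17 should attack from the α face and set the new C4 as 4α (3,4-trans).

Step 12
Reactants: 20 dodeca-O-benzyl 3-O-acetylcatechin-(4α→8)-catechin-(4α→8)-catechin; 19 (2R,3S,4S)-3-O-acetyl-5,7,3',4'-tetra-O-benzyl-4-(2-ethoxyethoxy)catechin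
Product: 21 hexadeca-O-benzyl tetramer with 3-O-acetyl groups on the first and second unit
Conditions: TMSOTf (0.2 equiv), CH2Cl2, −78 °C → −40 °C, slow addition of 19 (1.0 equiv)
Reagents that add atoms: none
Why: The same acetate-directed flavan-4-yl cation coupling should join C4 of the new top unit to C8 of the acetylated upper unit of 20 and set this C4 as 4α.

Step 13
Reactants: 21 hexadeca-O-benzyl tetramer with 3-O-acetyl groups on the first and second unit
Product: 22 hexadeca-O-benzyl catechin-(4α→8)-catechin-(4α→8)-catechin-(4α→8)-catechin (all four 3-OH free)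
Conditions: NaOMe (cat.), MeOH/THF, 40 °C
Reagents that add atoms: none
Why: Zemplén transesterification removes both acetates, while benzyl ethers, interflavan bonds and all stereocenters are stable to catalytic methoxide.

Step 14
Reactants: 22 hexadeca-O-benzyl catechin-(4α→8)-catechin-(4α→8)-catechin-(4α→8)-catechin
Product: 23 catechin-(4α→8)-catechin-(4α→8)-catechin-(4α→8)-catechin (CNP0236700.2)
Conditions: H2 (1 atm), Pd(OH)2/C, THF/MeOH/H2O, rt
Reagents that add atoms: none
Why: Catalytic hydrogenolysis of the sixteen benzyl ethers under neutral conditions should leave the acid-labile interflavan bonds and every stereocenter intact.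

Compound list
1 | 1,3,5-trifluorobenzene | Fc1cc(F)cc(F)c1 | starting material
2 | 1,3-bis(benzyloxy)-5-fluorobenzene | Fc1cc(OCc2ccccc2)cc(OCc2ccccc2)c1 | intermediate
3 | [2,4-bis(benzyloxy)-6-fluorophenyl]lithium | [Li]c1c(F)cc(OCc2ccccc2)cc1OCc1ccccc1 | intermediate
4 | [2,4-bis(benzyloxy)-6-fluorophenyl]magnesium bromide | Br[Mg]c1c(F)cc(OCc2ccccc2)cc1OCc1ccccc1 | intermediate
5 | 1,5-bis(benzyloxy)-3-fluoro-2-[(phenylsulfanyl)methyl]benzene | Fc1cc(OCc2ccccc2)cc(OCc2ccccc2)c1CSc1ccccc1 | intermediate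
6 | 2-bromo-1-[3,4-bis(benzyloxy)phenyl]ethan-1-one | O=C(CBr)c1ccc(OCc2ccccc2)c(OCc2ccccc2)c1 | starting material
7 | (1R)-2-bromo-1-[3,4-bis(benzyloxy)phenyl]ethan-1-ol | O[C@@H](CBr)c1ccc(OCc2ccccc2)c(OCc2ccccc2)c1 | intermediate
8 | (2R)-2-[3,4-bis(benzyloxy)phenyl]oxirane | C1O[C@@H]1c1ccc(OCc2ccccc2)c(OCc2ccccc2)c1 | intermediate
9 | {[2,4-bis(benzyloxy)-6-fluorophenyl](phenylsulfanyl)methyl}lithium | [Li]C(Sc1ccccc1)c1c(F)cc(OCc2ccccc2)cc1OCc1ccccc1 | intermediate
10 | lithium (1S)-1-[3,4-bis(benzyloxy)phenyl]-3-[2,4-bis(benzyloxy)-6-fluorophenyl]-3-(phenylsulfanyl)propan-1-olate (both C3 epimers) | [Li+].[O-][C@H](c1ccc(OCc2ccccc2)c(OCc2ccccc2)c1)CC(Sc1ccccc1)c1c(F)cc(OCc2ccccc2)cc1OCc1ccccc1 | intermediate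
11 | (2S,4RS)-5,7-bis(benzyloxy)-2-[3,4-bis(benzyloxy)phenyl]-4-(phenylsulfanyl)chromane | c1(OCc3ccccc3)cc(OCc3ccccc3)c2c(c1)O[C@H](c1ccc(OCc3ccccc3)c(OCc3ccccc3)c1)CC2Sc1ccccc1 | intermediate
12 | (2S)-5,7-bis(benzyloxy)-2-[3,4-bis(benzyloxy)phenyl]-4-(phenylsulfinyl)chromane (mixture at C4 and S) | c1(OCc3ccccc3)cc(OCc3ccccc3)c2c(c1)O[C@H](c1ccc(OCc3ccccc3)c(OCc3ccccc3)c1)CC2S(=O)c1ccccc1 | intermediate
13 | (2S)-5,7-bis(benzyloxy)-2-[3,4-bis(benzyloxy)phenyl]-2H-chromene | c1(OCc3ccccc3)cc(OCc3ccccc3)c2c(c1)O[C@H](c1ccc(OCc3ccccc3)c(OCc3ccccc3)c1)C=C2 | intermediate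
14 | (+)-catechin, (2R,3S)-2-(3,4-dihydroxyphenyl)chromane-3,5,7-triol | Oc1cc(O)c2c(c1)O[C@H](c1ccc(O)c(O)c1)[C@@H](O)C2 | starting material
15 | 5,7,3',4'-tetra-O-benzyl-(+)-catechin | c1(OCc3ccccc3)cc(OCc3ccccc3)c2c(c1)O[C@H](c1ccc(OCc3ccccc3)c(OCc3ccccc3)c1)[C@@H](O)C2 | intermediate
16 | (2R)-5,7-bis(benzyloxy)-2-[3,4-bis(benzyloxy)phenyl]-3β,4β-epoxychromane (oxirane oxygen trans to the C2 aryl group) | c1(OCc3ccccc3)cc(OCc3ccccc3)c2c(c1)O[C@H](c1ccc(OCc3ccccc3)c(OCc3ccccc3)c1)[C@H]3O[C@@H]23 | intermediate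
17 | octa-O-benzyl catechin-(4α→8)-catechin (both 3-OH free) | c1(OCc3ccccc3)cc(OCc3ccccc3)c2c(c1)O[C@H](c1ccc(OCc3ccccc3)c(OCc3ccccc3)c1)[C@@H](O)[C@@H]2c1c(OCc3ccccc3)cc(OCc3ccccc3)c2c1O[C@H](c1ccc(OCc3ccccc3)c(OCc3ccccc3)c1)[C@@H](O)C2 | intermediate
18 | (2R,3S,4S)-5,7,3',4'-tetra-O-benzyl-4-(2-ethoxyethoxy)catechin | c1(OCc3ccccc3)cc(OCc3ccccc3)c2c(c1)O[C@H](c1ccc(OCc3ccccc3)c(OCc3ccccc3)c1)[C@@H](O)[C@H]2OCCOCC | intermediate
19 | (2R,3S,4S)-3-O-acetyl-5,7,3',4'-tetra-O-benzyl-4-(2-ethoxyethoxy)catechin | c1(OCc3ccccc3)cc(OCc3ccccc3)c2c(c1)O[C@H](c1ccc(OCc3ccccc3)c(OCc3ccccc3)c1)[C@@H](OC(C)=O)[C@H]2OCCOCC | intermediate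
20 | dodeca-O-benzyl 3-O-acetylcatechin-(4α→8)-catechin-(4α→8)-catechin | c1(OCc3ccccc3)cc(OCc3ccccc3)c2c(c1)O[C@H](c1ccc(OCc3ccccc3)c(OCc3ccccc3)c1)[C@@H](OC(C)=O)[C@@H]2c1c(OCc3ccccc3)cc(OCc3ccccc3)c2c1O[C@H](c1ccc(OCc3ccccc3)c(OCc3ccccc3)c1)[C@@H](O)[C@@H]2c1c(OCc3ccccc3)cc(OCc3ccccc3)c2c1O[C@H](c1ccc(OCc3ccccc3)c(OCc3ccccc3)c1)[C@@H](O)C2 | intermediate
21 | hexadeca-O-benzyl tetramer with 3-O-acetyl groups on the first and second unit | c1(OCc3ccccc3)cc(OCc3ccccc3)c2c(c1)O[C@H](c1ccc(OCc3ccccc3)c(OCc3ccccc3)c1)[C@@H](OC(C)=O)[C@@H]2c1c(OCc3ccccc3)cc(OCc3ccccc3)c2c1O[C@H](c1ccc(OCc3ccccc3)c(OCc3ccccc3)c1)[C@@H](OC(C)=O)[C@@H]2c1c(OCc3ccccc3)cc(OCc3ccccc3)c2c1O[C@H](c1ccc(OCc3ccccc3)c(OCc3ccccc3)c1)[C@@H](O)[C@@H]2c1c(OCc3ccccc3)cc(OCc3ccccc3)c2c1O[C@H](c1ccc(OCc3ccccc3)c(OCc3ccccc3)c1)[C@@H](O)C2 | intermediate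
22 | hexadeca-O-benzyl catechin-(4α→8)-catechin-(4α→8)-catechin-(4α→8)-catechin | c1(OCc3ccccc3)cc(OCc3ccccc3)c2c(c1)O[C@H](c1ccc(OCc3ccccc3)c(OCc3ccccc3)c1)[C@@H](O)[C@@H]2c1c(OCc3ccccc3)cc(OCc3ccccc3)c2c1O[C@H](c1ccc(OCc3ccccc3)c(OCc3ccccc3)c1)[C@@H](O)[C@@H]2c1c(OCc3ccccc3)cc(OCc3ccccc3)c2c1O[C@H](c1ccc(OCc3ccccc3)c(OCc3ccccc3)c1)[C@@H](O)[C@@H]2c1c(OCc3ccccc3)cc(OCc3ccccc3)c2c1O[C@H](c1ccc(OCc3ccccc3)c(OCc3ccccc3)c1)[C@@H](O)C2 | intermediate
23 | catechin-(4α→8)-catechin-(4α→8)-catechin-(4α→8)-catechin (CNP0236700.2) | Oc1cc(O)c2c(c1)O[C@H](c1ccc(O)c(O)c1)[C@@H](O)[C@@H]2c1c(O)cc(O)c2c1O[C@H](c1ccc(O)c(O)c1)[C@@H](O)[C@@H]2c1c(O)cc(O)c2c1O[C@H](c1ccc(O)c(O)c1)[C@@H](O)[C@@H]2c1c(O)cc(O)c2c1O[C@H](c1ccc(O)c(O)c1)[C@@H](O)C2 | target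

Total step count: 14 steps.
Longest linear sequence: 9 steps (1, 2, 5, 6, 8, 11, 12, 13, 14; the branch 3, 4, 5, 6, 8, 11, 12, 13, 14 is equally long).

Steps most likely to fail

Step 5. The lithium counter-ion may steer the carbanion to the benzylic carbon of the electron-rich oxirane or trigger its rearrangement to an arylacetaldehyde, and fluoride displacement may stall at the alkoxide stage. The fallback sets out from 7 and 5 and returns to the route at 11; it replaces the oxirane by a primary bromide and separates the two bond formations. Bromohydrin 7 is silylated (TBSCl, imidazole, DMF) to (R)-{2-bromo-1-[3,4-bis(benzyloxy)phenyl]ethoxy}(tert-butyl)dimethylsilane F1. The lithiated sulfide from 5 (LiN(i-Pr)2, THF/DMPU) is alkylated by F1 in an SN2 reaction at CH2Br to give tert-butyl{(1S)-1-[3,4-bis(benzyloxy)phenyl]-3-[2,4-bis(benzyloxy)-6-fluorophenyl]-3-(phenylsulfanyl)propoxy}dimethylsilane F2. Bu4NF in THF frees (1S)-1-[3,4-bis(benzyloxy)phenyl]-3-[2,4-bis(benzyloxy)-6-fluorophenyl]-3-(phenylsulfanyl)propan-1-ol F3, and KH in DMF closes the pyran by SNAr to give 11.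

Step 8. The very labile epoxide may ionise and add to unreacted electron-rich chromene before the nucleophile is present, and dioxirane delivery may not be fully face-selective. The fallback sets out from 13 and returns at 17; it uses a stable diol as the C4 electrophile. Upjohn dihydroxylation of 13 (OsO4 cat., N-methylmorpholine N-oxide, acetone/H2O) on the face opposite to the C2 aryl group should give (2R,3S,4S)-5,7-bis(benzyloxy)-2-[3,4-bis(benzyloxy)phenyl]chromane-3,4-diol F4. TiCl4-promoted condensation of F4 with 15 (CH2Cl2, −78 °C), the classical flavan-3,4-diol coupling, then gives 17 by attack trans to the 3-oxygen.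

Step 12. At equimolar stoichiometry the electrophile 19 may condense with itself through its own free C8, the chain may grow beyond the tetramer, and attack at C6 may compete. The fallback sets out from 19 and 17 and returns at 21; it is convergent and replaces steps 11 and 12. Self-condensation of 19 is run deliberately under a mild Lewis acid (Zn(OTf)2, CH2Cl2) to give the dimeric electrophile 3-O-acetyl-5,7,3',4'-tetra-O-benzylcatechin-(4α→8)-[3-O-acetyl-5,7,3',4'-tetra-O-benzyl-4β-(2-ethoxyethoxy)catechin] F5. After purification F5 is condensed with dimer 17 (TMSOTf, CH2Cl2, −78 °C) to give 21 directly.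

Further compounds
F1 | step 5 | (R)-{2-bromo-1-[3,4-bis(benzyloxy)phenyl]ethoxy}(tert-butyl)dimethylsilane | CC(C)(C)[Si](C)(C)O[C@@H](CBr)c1ccc(OCc2ccccc2)c(OCc2ccccc2)c1
F2 | step 5 | tert-butyl{(1S)-1-[3,4-bis(benzyloxy)phenyl]-3-[2,4-bis(benzyloxy)-6-fluorophenyl]-3-(phenylsulfanyl)propoxy}dimethylsilane | CC(C)(C)[Si](C)(C)O[C@H](c1ccc(OCc2ccccc2)c(OCc2ccccc2)c1)CC(Sc1ccccc1)c1c(F)cc(OCc2ccccc2)cc1OCc1ccccc1
F3 | step 5 | (1S)-1-[3,4-bis(benzyloxy)phenyl]-3-[2,4-bis(benzyloxy)-6-fluorophenyl]-3-(phenylsulfanyl)propan-1-ol | O[C@H](c1ccc(OCc2ccccc2)c(OCc2ccccc2)c1)CC(Sc1ccccc1)c1c(F)cc(OCc2ccccc2)cc1OCc1ccccc1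
F4 | step 8 | (2R,3S,4S)-5,7-bis(benzyloxy)-2-[3,4-bis(benzyloxy)phenyl]chromane-3,4-diol | c1(OCc3ccccc3)cc(OCc3ccccc3)c2c(c1)O[C@H](c1ccc(OCc3ccccc3)c(OCc3ccccc3)c1)[C@@H](O)[C@H]2O
F5 | step 12 | 3-O-acetyl-5,7,3',4'-tetra-O-benzylcatechin-(4α→8)-[3-O-acetyl-5,7,3',4'-tetra-O-benzyl-4β-(2-ethoxyethoxy)catechin] | c1(OCc3ccccc3)cc(OCc3ccccc3)c2c(c1)O[C@H](c1ccc(OCc3ccccc3)c(OCc3ccccc3)c1)[C@@H](OC(C)=O)[C@@H]2c1c(OCc3ccccc3)cc(OCc3ccccc3)c2c1O[C@H](c1ccc(OCc3ccccc3)c(OCc3ccccc3)c1)[C@@H](OC(C)=O)[C@H]2OCCOCC
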